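## Structural features

The target is a 4H-chromen-4-one: a benzene ring (ring A) fused through C4a and C8a to a γ-pyranone (ring C). A 4-hydroxyphenyl group (ring B) is attached to C2 through an ether oxygen, not through a carbon–carbon bond. Ring A is pentasubstituted: C5 carries a free hydroxyl hydrogen-bonded to the C4 carbonyl, C6 a hydrogen, C7 a methoxy group, C8 a 3-methylbut-2-enyl (prenyl) chain and C8a the ring oxygen O1. There is no stereocentre and no stereogenic double bond, so the problem is one of regiochemistry and functional-group tolerance. The fragile parts are the prenyl double bond (protic and Lewis acids, electrophilic oxidants, hydrogenation) and C2, a vinylogous carbonate carbon open to addition–elimination by hard nucleophiles. The real difficulty is to place three different oxygen functions and the prenyl group on four adjacent ring A positions without selective alkylation of a phloroglucinol, and then to attach an aryloxy group at C2. The key step exploits the fact that C8a–C8–C7–C6 has the oxidation pattern and branching of C1–C4 of a 2-prenylated acetoacetate, while C4a–C5 with the C4 carbon is a propiolate. Joining the two across C4a–C8a and C5–C6 builds ring A with every substituent already in place.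

## Logic of the disconnections

19 ⇒ 18. The ring B O–Si bond is cut first, because the ring B phenol must stay masked through the organolithium chemistry and a silyl ether can be removed last with buffered fluoride. Nothing is gained in skeleton, but the last forward step then touches neither the prenyl group nor C2. The demand is a fluoride source buffered well enough that no hard base adds to C2.

18 ⇒ 17. The O–CH3 bond at C5 is cut next. The C5 oxygen is carried as a methyl ether because it is brought in as an alkoxide, and of the two ring A methyl ethers only this one is chelated to the C4 carbonyl. The gain is that ring A needs no third protecting group. The forward step must cleave one aryl methyl ether by chelation control at low temperature without adding acid across the prenyl double bond.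

17 ⇒ 11 + 15 (through 16). Ring C is opened at O1–C2 and C3–C4. This removes C2 and C3 as a two-carbon alkyne that already carries the ring B ether oxygen, so the aryloxy group is never installed on a preformed pyranone, and ring A is left as a salicylate. A bicyclic vinylogous carbonate becomes an ester and an acetylide. The forward step requires that the ester of 11 take up one acetylide and no more, and that the ortho phenol then add to the oxygen-bearing alkyne carbon (6-endo).

15 ⇒ 14 ⇒ 12 + 13. The alkynyl C–O bond is traced to a vinylic C–O bond, formed by adding the phenol of 12 to the two-carbon unit of 13; two chlorine atoms later leave to unveil the triple bond. This replaces an unstable aryloxyalkyne by a storable dichlorovinyl ether. The demand is that the silyl ether of 12 survive the basic vinylation and the alkyllithium.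

11 ⇒ 10. The C–O bond at the future C5 is cut to a C–Br bond. An oxygen on the alkyne carbon would make the dienophile of the key step electron-rich and inert, whereas bromine keeps it electrophilic and can be exchanged afterwards. The forward step is a copper-mediated alkoxylation that must tolerate a free phenol, an ester and the prenyl group.

10 ⇒ 5 + 7 (through 8 and 9). Ring A is cut at C4a–C8a and C5–C6. Both fragments become acyclic and each carries its substituents in a fixed order, so the regiochemistry of a pentasubstituted benzene reduces to the polarity matching of one cycloaddition. Two skeletal bonds and the ring are removed in a single operation. The forward step demands one sense of addition, aromatization by loss of an alcohol and not of the silanol, and survival of the C–Br bond.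

7 ⇒ 6. The C(sp)–Br bond is cut; the terminal alkyne is an article of commerce and its bromination is routine.

5 ⇒ 4 ⇒ 3 ⇒ 1 + 2. The ketene acetal O–Si bond, then the enol ether O–CH3 bond, then the C–C bond between the future C8 and the prenyl chain are cut in turn. The prenyl group is thus attached to a simple β-keto ester, where only one carbon is nucleophilic, and not to an arene. The forward steps must avoid dialkylation, keep the trisubstituted alkene away from strong acid during enol ether formation, and deprotonate the γ-methyl group selectively.

## Other disconnections considered

Alternative 1: The pyranone is cut at C3–C4 and O1–C2 at the chromanone oxidation level. Irradiation of the benzodioxinone A1 would expel its ketal bridge as a volatile ketone and set free the quinoketene A3. A3 should add the aryl vinyl ether A2 as a hetero-diene, ketene carbon to the CH2 terminus and carbonyl oxygen to the oxygen-bearing carbon, giving the racemic 2-aryloxychromanone A4.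
- In its favour: the step is neutral, needs no reagent, is convergent and forms both pyranone bonds at once with unambiguous regiochemistry. It also avoids acetylide addition to a hindered ester. On these points it is the better plan.
- Against it: A4 is one oxidation level too low and is a mixed aryl acetal β to a ketone. The late dehydrogenation must outrun β-elimination of the aryloxide and retro-oxa-Michael ring opening, and the usual enone-forming oxidants threaten the prenyl alkene.
- Against it also: A1 already holds the whole ring A pattern, so the regiochemical problem is only moved into its preparation from a phloroglucinol acid (selective O-methylation, mono-C-prenylation).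
- Comparison: both plans rest on a pericyclic key step and both still need 5-O-demethylation and desilylation. The chosen plan fixes the ring A pattern through an acyclic precursor and reaches the chromone oxidation state directly, so it should be shorter overall.

Alternative 2: The cut is C4–C4a. The acid A5, activated as a mixed anhydride, would acylate the trioxygenated ring at the only position within reach and give the chromone A6.
- In its favour: the pyranone forms at the correct oxidation state, the attacked carbon is the most electron-rich one available, and the C5 oxygen is present from the start. No halogen placeholder or copper step is needed, which makes it the better plan on those points, and on paper the sequence after the key step is no longer than the chosen one.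
- Against it: A5 is a ketene bis(aryl) acetal. It should be acid-labile (hydrolysis to a malonic half ester, then decarboxylation) under the strongly acidic acylation medium that also endangers the prenyl group.
- Against it also: A5 must be assembled by two successive additions of different phenols to a three-carbon electrophile, with a risk of scrambling, and its trioxygenated half again requires regioselective C-prenylation of a phloroglucinol ether.
- Against it also: A6 needs debenzylation without hydrogenolysis, next to a prenyl alkene, as well as 5-O-demethylation.
- Comparison: the two are equal in convergence; the chosen plan trades the acid-labile acrylic acid for a robust benzoate and keeps strong acid away from the prenyl group until one cold, final Lewis acid step.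

Alternative 3: Ring A is cut at C8–C8a and C6–C7 (ketene [2+2]) and at C4a–C8a (six-electron electrocyclization). Heating cyclobutenone A7 with the prenylated ynol ether A8 should give phenol A9 through a vinylketene, a vinylcyclobutenone and a dienylketene.
- In its favour: it is a reagent-free, well-established benzannulation whose regiochemistry follows from ketene and ynol ether polarity. It delivers the C5 oxygen directly, which is better than a bromine placeholder, and is the equal of the chosen step in bonds formed per operation.
- Against it: A9 has no carbon at C4a. An ortho-acylation must follow and must choose C4a over C6, both flanked by two oxygens, before ring C can be built.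
- Against it also: the 5-O-ethyl group must later be cleaved with the same Lewis acid problem, A8 is a volatile, acid-sensitive ynol ether, and A7 is not a shelf reagent.
- Comparison: the chosen cycloaddition installs the C4 carbon as an ester next to the free phenol in the same step, so ring C follows in one operation; alternative 3 would need more steps after its key step.

Key step: step 5

Remark on the chemistry: the atom mapping 5 + 7 → 10 → ring A of 19 was re-derived and the structures needed no correction. The double-bond geometries drawn for 4 and for the ketene acetal of 5 are assumed immaterial, since both disappear on the way to 10. The only tightening of the precursor design is practical: 5 is used at once after a non-aqueous work-up and the aromatization is finished with cold dilute acid.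

## Route

Step 1
Reactants: 1 methyl acetoacetate; 2 prenyl bromide (1-bromo-3-methylbut-2-ene)
Product: 3 methyl 2-acetyl-5-methylhex-4-enoate (racemic; the α-stereocentre is labile and vanishes in step 2)
Conditions: K2CO3, acetone, reflux (1 in slight excess)
Reagents that add atoms: none
Why: C-alkylation of a β-keto ester enolate by an allylic bromide (SN2) is standard; a slight excess of 1 and a mild carbonate base should hold back dialkylation.

Step 2
Reactants: 3 methyl 2-acetyl-5-methylhex-4-enoate
Product: 4 methyl (E)-3-methoxy-2-(3-methylbut-2-enyl)but-2-enoate
Conditions: HC(OMe)3, MeOH, TsOH·H2O (cat.), rt; Et3N; distillation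
Reagents that add atoms: trimethyl orthoformate, COC(OC)OC
Why: Acid-catalysed enol etherification of a β-keto ester with an orthoformate gives the conjugated 3-methoxy enoate; a catalytic sulfonic acid at room temperature, neutralized before heating, should not add methanol across the trisubstituted alkene.

Step 3
Reactants: 4 methyl (E)-3-methoxy-2-(3-methylbut-2-enyl)but-2-enoate
Product: 5 (1Z)-1,3-dimethoxy-2-(3-methylbut-2-enyl)-1-(trimethylsilyloxy)buta-1,3-diene (one ketene acetal geometry drawn; either serves)
Conditions: LiN(iPr)2, THF, −78 °C; Me3SiCl, −78 °C to rt; non-aqueous work-up, used at once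
Reagents that add atoms: chlorotrimethylsilane, C[Si](C)(C)Cl
Why: Kinetic γ-deprotonation of a 3-alkoxy enoate gives the extended ester dienolate, which is silylated on oxygen to the vinylogous silyl ketene acetal; the allylic CH2 of the prenyl chain is not acidified by the ester and should stay untouched.

Step 4
Reactants: 6 methyl propiolate
Product: 7 methyl 3-bromopropiolate
Conditions: N-bromosuccinimide, AgNO3 (cat.), acetone, rt
Reagents that add atoms: N-bromosuccinimide, O=C1CCC(=O)N1Br
Why: Electrophilic bromination of a terminal alkyne through its silver acetylide (monovalent silver catalysis) is the standard preparation of 1-bromoalkynes and is established for this ester.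

Step 5
Reactants: 5 (1Z)-1,3-dimethoxy-2-(3-methylbut-2-enyl)-1-(trimethylsilyloxy)buta-1,3-diene; 7 methyl 3-bromopropiolate
Product: 10 methyl 6-bromo-2-hydroxy-4-methoxy-3-(3-methylbut-2-enyl)benzoate, via cycloadduct 8 (not isolated), via aryl trimethylsilyl ether 9 (not isolated)
Conditions: PhMe, 0 °C to rt, then 60 °C; then 0.5 M HCl, THF, 0 °C, brief
Reagents that add atoms: none
Why: The vinylogous ketene acetal 5 is most nucleophilic at its CH2 terminus, which should attack the bromine-bearing β-carbon of ynoate 7 while the ketene acetal carbon bonds to the ester-bearing α-carbon, in an asynchronous (at the limit stepwise, Mukaiyama–Michael then ring closure) [4+2] cycloaddition that forms C5–C6 and C4a–C8a (chromone numbering) and gives the cyclohexa-1,4-diene 8. Ring A is thus closed by an intermolecular Diels–Alder reaction in which four carbons come from the diene and two from the alkyne. In 8 the mixed ketal carbon lies 1,4 to the ring CH2, so loss of methanol across these positions aromatizes the ring to silyl ether 9 without an oxidant, and cold dilute acid then cleaves the O–Si bond to phenol 10; if desilylation comes first, the hemiketal loses methanol and enolizes to the same phenol. The closest known reaction type is the aromatizing Diels–Alder reaction of 1,1,3-trioxygenated butadienes with alkynoates and haloquinones. The only transient stereocentre is the ketal carbon of racemic 8, which is erased on aromatization, so no stereocontrol is needed. The selectivity needed is regiochemical and rests on matched polarization, the largest HOMO coefficient of 5 lying at the CH2 terminus and the largest LUMO coefficient of 7 at the carbon β to the ester, which bromine should not override; this places the hydroxyl between ester and prenyl and the bromine at the future C5. Bromine sits on an sp2 carbon in 8, so dehydrobromination cannot compete with methanol loss. The acid treatment is kept cold and short so that the new ortho-prenyl phenol does not cyclize to a chroman.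

Step 6
Reactants: 10 methyl 6-bromo-2-hydroxy-4-methoxy-3-(3-methylbut-2-enyl)benzoate
Product: 11 methyl 2-hydroxy-4,6-dimethoxy-3-(3-methylbut-2-enyl)benzoate
Conditions: NaOMe (excess), CuBr (10 mol %), MeOH–DMF, 100 °C; dilute acid work-up
Reagents that add atoms: sodium methoxide, C[O-].[Na+]
Why: Ullmann-type methoxylation of an aryl bromide catalysed by monovalent copper (CuBr) is classical for bromophenols and is helped here by the ortho ester; methoxide exchange at the methyl ester is degenerate and the prenyl group is inert to base.

Step 7
Reactants: 12 4-(tert-butyldimethylsilyloxy)phenol; 13 trichloroethylene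
Product: 14 tert-butyl{4-[(E)-1,2-dichloroethenoxy]phenoxy}dimethylsilane
Conditions: K2CO3, DMF, 60 °C
Reagents that add atoms: none
Why: Base converts trichloroethylene to dichloroacetylene in situ and the phenoxide adds to it in anti fashion, the known route from phenols to (E)-1,2-dichlorovinyl aryl ethers; anhydrous carbonate and moderate temperature are chosen to spare the aryl silyl ether.

Step 8
Reactants: 14 tert-butyl{4-[(E)-1,2-dichloroethenoxy]phenoxy}dimethylsilane; 11 methyl 2-hydroxy-4,6-dimethoxy-3-(3-methylbut-2-enyl)benzoate
Product: 17 2-[4-(tert-butyldimethylsilyloxy)phenoxy]-5,7-dimethoxy-8-(3-methylbut-2-enyl)-4H-chromen-4-one, via lithium aryloxyacetylide 15 (not isolated), via hydroxyaryl ynone 16 (not isolated)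
Conditions: 14 (3 equiv), n-BuLi (6 equiv), THF, −78 to −40 °C; then lithium phenoxide of 11 [LiN(SiMe3)2, 1 equiv], THF, −78 to 0 °C; NH4Cl; then K2CO3 (cat.), acetone, rt
Reagents that add atoms: none
Why: Dehydrochlorination and chlorine–lithium exchange turn the dichlorovinyl ether into the lithium alkynyl ether 15, a slender nucleophile that should add once to the lithium-chelated, planar salicylate ester (nucleophilic acyl substitution). The resulting ortho-oxido ynone is a vinylogous carboxylate and is deactivated toward a second addition. Ynone 16 should then close by 6-endo-dig oxa-Michael addition, because the alkyne carbon bearing the aryloxy group is both β to the carbonyl and the electrophilic carbon of the ynol ether.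

Step 9
Reactants: 17 2-[4-(tert-butyldimethylsilyloxy)phenoxy]-5,7-dimethoxy-8-(3-methylbut-2-enyl)-4H-chromen-4-one
Product: 18 2-[4-(tert-butyldimethylsilyloxy)phenoxy]-5-hydroxy-7-methoxy-8-(3-methylbut-2-enyl)-4H-chromen-4-one
Conditions: BCl3 (1 M in CH2Cl2), CH2Cl2, −78 to −20 °C; cold NaHCO3 quench
Reagents that add atoms: none
Why: Chelation-controlled demethylation: BCl3 binds the C4 carbonyl and the peri 5-methoxy oxygen in a six-membered chelate and chloride removes that methyl group only, leaving the 7-methyl ether. No protic acid forms before the cold buffered quench, and the prenyl group has no neighbouring free hydroxyl to cyclize onto.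

Step 10
Reactants: 18 2-[4-(tert-butyldimethylsilyloxy)phenoxy]-5-hydroxy-7-methoxy-8-(3-methylbut-2-enyl)-4H-chromen-4-one
Product: 19 5-hydroxy-2-(4-hydroxyphenoxy)-7-methoxy-8-(3-methylbut-2-enyl)-4H-chromen-4-one (7-O-methylepimedonin G)
Conditions: Bu4NF, AcOH (1:1), THF, 0 °C
Reagents that add atoms: none
Why: Fluoride cleavage of an aryl silyl ether is fast at 0 °C; buffering with acetic acid keeps hydroxide and naked phenoxide away from the electrophilic C2 of the 2-aryloxychromone.

## Compound list

1 | methyl acetoacetate | COC(=O)CC(C)=O | starting material
2 | prenyl bromide (1-bromo-3-methylbut-2-ene) | CC(C)=CCBr | starting material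
3 | methyl 2-acetyl-5-methylhex-4-enoate (racemic) | COC(=O)C(CC=C(C)C)C(C)=O | intermediate
4 | methyl (E)-3-methoxy-2-(3-methylbut-2-enyl)but-2-enoate | CO/C(C)=C(\CC=C(C)C)C(=O)OC | intermediate
5 | (1Z)-1,3-dimethoxy-2-(3-methylbut-2-enyl)-1-(trimethylsilyloxy)buta-1,3-diene | C=C(OC)/C(CC=C(C)C)=C(/OC)O[Si](C)(C)C | intermediate
6 | methyl propiolate | C#CC(=O)OC | starting material
7 | methyl 3-bromopropiolate | COC(=O)C#CBr | intermediate
8 | methyl 2-bromo-4,6-dimethoxy-5-(3-methylbut-2-enyl)-6-(trimethylsilyloxy)cyclohexa-1,4-diene-1-carboxylate (racemic, not isolated) | COC(=O)C1=C(Br)CC(OC)=C(CC=C(C)C)C1(OC)O[Si](C)(C)C | intermediate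
9 | methyl 6-bromo-4-methoxy-3-(3-methylbut-2-enyl)-2-(trimethylsilyloxy)benzoate (not isolated) | COC(=O)c1c(Br)cc(OC)c(CC=C(C)C)c1O[Si](C)(C)C | intermediate
10 | methyl 6-bromo-2-hydroxy-4-methoxy-3-(3-methylbut-2-enyl)benzoate | COC(=O)c1c(Br)cc(OC)c(CC=C(C)C)c1O | intermediate
11 | methyl 2-hydroxy-4,6-dimethoxy-3-(3-methylbut-2-enyl)benzoate | COC(=O)c1c(OC)cc(OC)c(CC=C(C)C)c1O | intermediate
12 | 4-(tert-butyldimethylsilyloxy)phenol | CC(C)(C)[Si](C)(C)Oc1ccc(O)cc1 | starting material
13 | trichloroethylene | ClC=C(Cl)Cl | starting material
14 | tert-butyl{4-[(E)-1,2-dichloroethenoxy]phenoxy}dimethylsilane | Cl/C=C(/Cl)Oc1ccc(O[Si](C)(C)C(C)(C)C)cc1 | intermediate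
15 | lithium 2-[4-(tert-butyldimethylsilyloxy)phenoxy]ethyn-1-ide (not isolated) | [Li]C#COc1ccc(O[Si](C)(C)C(C)(C)C)cc1 | intermediate
16 | 1-[2-hydroxy-4,6-dimethoxy-3-(3-methylbut-2-enyl)phenyl]-3-[4-(tert-butyldimethylsilyloxy)phenoxy]prop-2-yn-1-one (not isolated) | COc1cc(OC)c(C(=O)C#COc2ccc(O[Si](C)(C)C(C)(C)C)cc2)c(O)c1CC=C(C)C | intermediate
17 | 2-[4-(tert-butyldimethylsilyloxy)phenoxy]-5,7-dimethoxy-8-(3-methylbut-2-enyl)-4H-chromen-4-one | COc1cc(OC)c2c(=O)cc(Oc3ccc(O[Si](C)(C)C(C)(C)C)cc3)oc2c1CC=C(C)C | intermediate
18 | 2-[4-(tert-butyldimethylsilyloxy)phenoxy]-5-hydroxy-7-methoxy-8-(3-methylbut-2-enyl)-4H-chromen-4-one | COc1cc(O)c2c(=O)cc(Oc3ccc(O[Si](C)(C)C(C)(C)C)cc3)oc2c1CC=C(C)C | intermediate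
19 | 5-hydroxy-2-(4-hydroxyphenoxy)-7-methoxy-8-(3-methylbut-2-enyl)-4H-chromen-4-one (7-O-methylepimedonin G) | COc1cc(O)c2c(=O)cc(Oc3ccc(O)cc3)oc2c1CC=C(C)C | target

## Step count and least certain steps

Total: 10 steps. Longest linear sequence: 8 steps (1, 2, 3, 5, 6, 8, 9, 10).

Step 5 (key step).
- What may go wrong: halophilic attack of the electron-rich ketene acetal on the bromine of 7 (bromine transfer in place of C–C bond formation), since a bromoalkyne with an acceptor group is also a source of electrophilic bromine. Other risks are premature hydrolysis of the diene, loss of silanol in place of methanol during aromatization, and acid-induced ring closure of the ortho-prenyl phenol during work-up.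
- Fallback: this gives up the cycloaddition for classical phloroglucinol chemistry and sets out from 2 and bought methyl 2,4,6-trihydroxybenzoate F1. C-Prenylation in cold aqueous KOH should give methyl 2,4,6-trihydroxy-3-(3-methylbut-2-enyl)benzoate F2. Methylation with two equivalents of Me2SO4 and K2CO3 in acetone should take the unchelated 4-hydroxyl and the less hindered of the two chelated hydroxyls, leaving the one beside the prenyl group. It comes back to the route at 11, bypassing 10 and step 6.

Step 8.
- What may go wrong: slow addition to an ester that is flanked on both sides and deactivated by the ortho phenoxide; a second acetylide addition to the ynone once it is released; conjugate addition of the expelled methoxide to the push–pull ynone; hydration of the ynol ether on work-up.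
- Fallback: this sets out from 11. Aminolysis with MeNH(OMe)·HCl and i-PrMgCl in THF should give the N-methoxy-N-methylamide 2-hydroxy-N,4,6-trimethoxy-N-methyl-3-(3-methylbut-2-enyl)benzamide F3. Its chelated tetrahedral adduct with 15 cannot collapse before the quench, so over-addition is excluded. Release of 16 and base-induced closure bring it back to the route at 17.

Step 9.
- What may go wrong: addition of hydrogen chloride across the prenyl double bond or Lewis acid-induced cation chemistry at that alkene if the mixture warms or the quench is slow; competing cleavage of the 7-methyl ether or the C2 aryloxy link on over-reaction. A sacrificial alkene such as 2-methylbut-2-ene can be added as an acid trap.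
- Fallback: this removes the Lewis acid altogether, sets out from 10 and omits step 6. Addition of 15 as in step 8 should give 1-[6-bromo-2-hydroxy-4-methoxy-3-(3-methylbut-2-enyl)phenyl]-3-[4-(tert-butyldimethylsilyloxy)phenoxy]prop-2-yn-1-one F4 (not isolated), which should close to 5-bromo-2-[4-(tert-butyldimethylsilyloxy)phenoxy]-7-methoxy-8-(3-methylbut-2-enyl)-4H-chromen-4-one F5. Miyaura borylation (B2pin2, PdCl2(dppf) with dppf = 1,1'-bis(diphenylphosphino)ferrocene, KOAc, dioxane, 80 °C) should give 2-[4-(tert-butyldimethylsilyloxy)phenoxy]-7-methoxy-8-(3-methylbut-2-enyl)-5-(4,4,5,5-tetramethyl-1,3,2-dioxaborolan-2-yl)-4H-chromen-4-one F6. Oxidation of the C–B bond with trimethylamine N-oxide in THF, under neutral conditions that spare both C2 and the alkene, comes back to the route at 18.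

Step 7.
- What may go wrong: silyl transfer between phenoxide oxygens under the basic conditions, which would scramble 12 into bis-silylated and unprotected hydroquinone and so into doubly vinylated material.
- Fallback: this reverses the order of the two O-functionalizations and sets out from 13 and bought hydroquinone F7, used in excess. Monovinylation under the conditions of step 7 should give 4-[(E)-1,2-dichloroethenoxy]phenol F8. Silylation with t-BuMe2SiCl and imidazole in DMF comes back to the route at 14.

## Further compounds

F1 | step 5 | methyl 2,4,6-trihydroxybenzoate | COC(=O)c1c(O)cc(O)cc1O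
F2 | step 5 | methyl 2,4,6-trihydroxy-3-(3-methylbut-2-enyl)benzoate | COC(=O)c1c(O)cc(O)c(CC=C(C)C)c1O
F3 | step 8 | 2-hydroxy-N,4,6-trimethoxy-N-methyl-3-(3-methylbut-2-enyl)benzamide | CON(C)C(=O)c1c(OC)cc(OC)c(CC=C(C)C)c1O
F4 | step 9 | 1-[6-bromo-2-hydroxy-4-methoxy-3-(3-methylbut-2-enyl)phenyl]-3-[4-(tert-butyldimethylsilyloxy)phenoxy]prop-2-yn-1-one | COc1cc(Br)c(C(=O)C#COc2ccc(O[Si](C)(C)C(C)(C)C)cc2)c(O)c1CC=C(C)C
F5 | step 9 | 5-bromo-2-[4-(tert-butyldimethylsilyloxy)phenoxy]-7-methoxy-8-(3-methylbut-2-enyl)-4H-chromen-4-one | COc1cc(Br)c2c(=O)cc(Oc3ccc(O[Si](C)(C)C(C)(C)C)cc3)oc2c1CC=C(C)C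
F6 | step 9 | 2-[4-(tert-butyldimethylsilyloxy)phenoxy]-7-methoxy-8-(3-methylbut-2-enyl)-5-(4,4,5,5-tetramethyl-1,3,2-dioxaborolan-2-yl)-4H-chromen-4-one | COc1cc(B2OC(C)(C)C(C)(C)O2)c2c(=O)cc(Oc3ccc(O[Si](C)(C)C(C)(C)C)cc3)oc2c1CC=C(C)C
F7 | step 7 | hydroquinone | Oc1ccc(O)cc1
F8 | step 7 | 4-[(E)-1,2-dichloroethenoxy]phenol | Cl/C=C(/Cl)Oc1ccc(O)cc1
A1 | alternative 1 | 5,7-dimethoxy-2,2-dimethyl-8-(3-methylbut-2-enyl)-4H-1,3-benzodioxin-4-one | COc1cc(OC)c2C(=O)OC(C)(C)Oc2c1CC=C(C)C
A2 | alternative 1 | tert-butyl(4-ethenoxyphenoxy)dimethylsilane | C=COc1ccc(O[Si](C)(C)C(C)(C)C)cc1
A3 | alternative 1 | 3,5-dimethoxy-2-(3-methylbut-2-enyl)-6-(oxomethylidene)cyclohexa-2,4-dien-1-one | O=C=C1C(=O)C(CC=C(C)C)=C(OC)C=C1OC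
A4 | alternative 1 | 5,7-dimethoxy-8-(3-methylbut-2-enyl)-2-[4-(tert-butyldimethylsilyloxy)phenoxy]chroman-4-one (racemic) | COc1cc(OC)c2C(=O)CC(Oc3ccc(O[Si](C)(C)C(C)(C)C)cc3)Oc2c1CC=C(C)C
A5 | alternative 2 | (Z)-3-[4-(benzyloxy)phenoxy]-3-[3,5-dimethoxy-2-(3-methylbut-2-enyl)phenoxy]prop-2-enoic acid | OC(=O)/C=C(\Oc1cc(OC)cc(OC)c1CC=C(C)C)Oc1ccc(OCc2ccccc2)cc1
A6 | alternative 2 | 2-[4-(benzyloxy)phenoxy]-5,7-dimethoxy-8-(3-methylbut-2-enyl)-4H-chromen-4-one | COc1cc(OC)c2c(=O)cc(Oc3ccc(OCc4ccccc4)cc3)oc2c1CC=C(C)C
A7 | alternative 3 | 3-ethoxycyclobut-2-en-1-one | CCOC1=CC(=O)C1
A8 | alternative 3 | 1-methoxy-5-methylhex-4-en-1-yne | COC#CCC=C(C)C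
A9 | alternative 3 | 5-ethoxy-3-methoxy-2-(3-methylbut-2-enyl)phenol | CCOc1cc(O)c(CC=C(C)C)c(OC)c1
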